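**Numbering used throughout:** 1 and 4 are the starting materials, 12 is the open-chain precursor of the key step, 13 its product, 16 the target. The full list follows the steps.

## Analysis of the target

The target 16 is an achiral diarylmethane: two hexasubstituted benzene rings joined by one CH2 group, with no stereocentre, so the problem is entirely one of regiochemistry. Ring A is a free acylphloroglucinol: A1 carries the propanoyl group, A2, A4 and A6 carry hydroxyls, A3 a methyl group and A5 the bridge. Ring B has the same skeleton with one oxygen methylated: B1 bridge, B2 OH, B3 propanoyl, B4 OH, B5 methyl, B6 OMe. Its methoxy group is para to the ring B ketone and its two hydroxyls are ortho to it. The sensitive features are five free phenols on electron-rich rings, two ortho-hydroxy aryl ketones that bind Lewis acids, and the CH2 bridge. The bridge can be cut by acid (ipso-protonation, retro-Friedel–Crafts) and, once both rings are phenolic, by base through a quinone methide. The difficulty is that no ring carbon is free in the target, so nothing can be corrected by a late aromatic substitution, and one O-methyl has to be told apart from five hydroxyls. The plan rests on ring A: oxygen on the alternate carbons A2, A4 and A6 with the acyl group on A1 is the pattern of a propionate-started triketide, and the A1–A6 bond is the bond a Claisen condensation makes. The bridge carbon sits on A5, the malonate-type carbon of that chain, so the bridge and ring B can be in place before ring A exists.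

## Retrosynthetic reasoning

**16 to 15 (two O–CH3 bonds of ring B).** The two hydroxyls of ring B flank the B3 ketone and the surviving methoxy is para to it. Ring B is therefore traced back to its trimethyl ether 15, and the ketone is used to select which two ethers fall. The forward reaction is a chelation-controlled ether cleavage by a boron Lewis acid. It must stop before the B6 ether, which has no neighbouring carbonyl.

**15 to 13 (B3–C(=O) bond).** In 13 ring A has no free carbon and ring B has exactly one, B3, between two methoxy groups. A Friedel–Crafts acylation can therefore go to one carbon only. A ring A hydroxyl is esterified in passing (14) and freed again by methanolysis while ring B is still fully etherified, so base cannot open the bridge.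

**13 to 12 (A1–A6 bond, the key disconnection).** Cutting A1–A6 opens ring A to the triketo ester 12. Its chain already holds every ring A substituent in order: the ester carbon C1 becomes A6, C2 with the arylmethyl group becomes A5, C3 becomes A4, C4 with its methyl becomes A3, C5 becomes A2, and C6 becomes A1 with C7–C9 as the propanoyl group. No other cut of ring A gives a precursor in which the bridge is attached to an ordinary enolisable sp3 carbon rather than to a crowded arene. The forward reaction has to make the C6 carbon attack the C1 ester (Claisen) rather than let the chain fold in another way.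

**12 to 11 (C7 carbonyl).** The C7 ketone is masked as a dioxolane in 11. The chain can then be assembled with strong base without a third acidic site, and the mask is removed by mild aqueous acid just before the ring closure.

**11 to 6 and 8 (C4–C5 bond).** The chain is cut between C4 and C5. C4 is the γ-carbon of the β-keto ester 6 and is nucleophilic in its dianion 9. C5 is the carbonyl of the Weinreb amide 8, which holds the adduct as the tetrahedral chelate 10 until work-up. The highly acidic C4–H of the product is therefore not exposed to unreacted dianion.

**8 to 7 to 4.** The amide comes from the ketal ester 7 by direct aminolysis, and 7 from methyl 3-oxopentanoate 4 by ketalisation. The same four-carbon keto ester thus supplies both halves of the chain.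

**6 to 5 to 3 and 4 (C2–CH2 bond).** The bridge carbon is attached to C2 as a C=C bond by Knoevenagel condensation of aldehyde 3 with 4, and alkene 5 is then hydrogenated. This avoids a 2,4,6-trialkoxybenzyl halide, which ionises and self-condenses readily.

**3 to 1 (B1–CHO bond).** The two free positions of 2,4,6-trimethoxytoluene 1 are equivalent, so formylation through the iminium salt 2 gives one aldehyde.

## Alternatives that were turned down

**Alternative 1: aryne addition to set the ring B ketone.**
- Disconnection: the B3–C(=O) and B4–O bonds of ring B, made together.
- Forward key step: the ortho-silyl aryl triflate A1 is converted by a fluoride source into the aryne spanning B3 and B4. The carboxylic acid A2 adds its oxygen to B4 and its acyl carbon ends on B3, giving the ortho-hydroxy ketone A3. In A3, B2 carries a benzyl ether, B6 the methyl ether, and B1 is still free.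
- For: one operation sets the ketone and its neighbouring hydroxyl. The three oxygens of ring B come out already differentiated, so no directed double demethylation is needed. On that point this plan is stronger than the chosen one.
- Against: the step works on a monomer. It forms no bond of ring A and does not touch the bridge, so ring A must be built separately and the halves joined at B1 by an acid-mediated arylmethylation, the operation most likely to scramble a methylene-bridged phloroglucinol. A1 is itself a pentasubstituted benzene with silicon and triflate on adjacent carbons, and making it costs several regiocontrolled aromatic steps. The benzyloxy group at B2 steers the oxygen nucleophile to B4 as required, but B4 is flanked by the B5 methyl, so the electronic preference works against sterics.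
- Comparison: the chosen route gives up pre-differentiated oxygens and accepts a ketone-directed ether cleavage at the end. In return it forms ring A, with all six substituents and the bridge, in one ring closure from a chain made in seven steps.

**Alternative 2: benzannulation of ring B onto the bridge.**
- Disconnection: ring B at B1–B2 and B5–B6, assembled from a four-carbon and a two-carbon piece.
- Forward key step: heating the cyclobutenone A4 opens it to a vinylketene, which adds across the alkynyl ether A5. Opening of the new four-membered ring and 6π-electrocyclisation give the phenol A6. In A6, B2 is a free hydroxyl, B4 an ethyl ether, B6 a methyl ether, and B1 carries the CH2 group to a tris-benzyl-protected ring A.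
- For: the regiochemistry is written into the two components, the conditions are neutral, and the ring B oxygens emerge as three different groups. That is as good as or better than the chosen route. The bridge is brought in as a propargylic CH2 and never as a benzylic cation.
- Against: A6 carries neither propanoyl group, since A1 and B3 are both still C–H. Two Friedel–Crafts acylations must follow on a substrate with three acid-labile benzyl ethers. The B4 ethyl ether must still be cleaved beside the B6 methyl ether, which again needs the B3 ketone as director, so the end-game problem returns with more steps. A5 has a CH2 group that is both propargylic and benzylic and can isomerise to the allene, and it needs a preformed, protected ring A.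
- Comparison: the chosen route is weaker in oxygen differentiation but shorter, and its ring closure delivers ring A with its ketone and free hydroxyls already present.

**Alternative 3: cycloaddition and cycloreversion to ring A.**
- Disconnection: ring A at A1–A2 and A5–A6.
- Forward key step: the silyloxy diene A8 is made from the dione A7 by O-methylation, alkylation beside the ketone with a ring B benzylic electrophile, and enol silylation. It adds the alkynyl ketone A9, and the bicyclic adduct loses its saturated two-carbon bridge on heating to leave the arene A10.
- For: like the chosen route it makes ring A with ketone, methyl and bridge in place and ring B as the inert trimethyl ether. The polarisation of diene and dienophile agrees on the regiochemistry, since the nucleophilic diene terminus carries the arylmethyl group and the electrophilic alkyne carbon carries the ethoxy group. Aromatisation is driven by loss of a gas, and there is no competing mode of ring closure. On that last point it is stronger than a polyketide folding, which has aldol and lactone alternatives.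
- Against: both diene termini are fully substituted, so the cycloaddition must create two quaternary bridgeheads, one beside the bulky arylmethyl group. A9 is a push–pull alkyne whose alkoxy group cancels much of the ketone's activation. The cycloreversion needs high temperature. A10 has a methyl ether on A2 and an ethyl ether on A6 that must both be removed, two ether cleavages beyond those on ring B. A8 also needs an alkylation with a labile electron-rich benzylic halide.
- Comparison: the chosen route has to win a competition between folding modes, but it gives ring A directly as the free triol under mild basic conditions and reaches its precursor with fewer and simpler steps.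

Key step: step 8

Remark on the chemistry: 6, 11 and 12 are racemic or diastereomeric mixtures at enolisable centres that disappear on aromatisation. In step 9 the ring A hydroxyl para to the ring A ketone is assumed to be the one esterified in passing (14); esters at the other two hydroxyls, if formed, are cleaved by the same methanolysis.

## Route

Step 1
Reactants: 1 2,4,6-trimethoxytoluene
Product: 3 2,4,6-trimethoxy-3-methylbenzaldehyde, via iminium chloride 2 (not isolated)
Conditions: POCl3, DMF, 0 °C → 60 °C; then H2O, NaOAc, rt
Reagents that add atoms: N,N-dimethylformamide (CN(C)C=O); water (O)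
Why: Vilsmeier–Haack formylation; the two free positions of 1 are equivalent and each is activated by three methoxy groups, and the iminium salt 2 deactivates the ring against a second attack before it is hydrolysed to 3.

Step 2
Reactants: 3 2,4,6-trimethoxy-3-methylbenzaldehyde; 4 methyl 3-oxopentanoate
Product: 5 methyl 3-oxo-2-[(2,4,6-trimethoxy-3-methylphenyl)methylidene]pentanoate (E/Z mixture)
Conditions: piperidine (cat.), AcOH (cat.), toluene, reflux, Dean–Stark
Reagents that add atoms: none
Why: Knoevenagel condensation; azeotropic removal of water drives the reaction of the electron-rich, di-ortho-substituted aldehyde, and the alkene geometry does not matter because the double bond is reduced next.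

Step 3
Reactants: 5 methyl 3-oxo-2-[(2,4,6-trimethoxy-3-methylphenyl)methylidene]pentanoate
Product: 6 methyl 3-oxo-2-[(2,4,6-trimethoxy-3-methylphenyl)methyl]pentanoate (racemic)
Conditions: H2 (1 atm), 10% Pd/C, EtOAc, rt
Reagents that add atoms: none
Why: Catalytic hydrogenation of an electron-poor alkylidene C=C; ketone, ester and aryl ethers are inert under these conditions, and the new C2 centre is racemic, enolisable and later erased.

Step 4
Reactants: 4 methyl 3-oxopentanoate
Product: 7 methyl 2-(2-ethyl-1,3-dioxolan-2-yl)acetate
Conditions: HOCH2CH2OH, p-TsOH·H2O (cat.), toluene, reflux, Dean–Stark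
Reagents that add atoms: ethane-1,2-diol (OCCO)
Why: Acid-catalysed ketalisation with azeotropic water removal; the ketone reacts and the ester does not.

Step 5
Reactants: 7 methyl 2-(2-ethyl-1,3-dioxolan-2-yl)acetate
Product: 8 2-(2-ethyl-1,3-dioxolan-2-yl)-N-methoxy-N-methylacetamide
Conditions: MeNH(OMe)·HCl, i-PrMgCl, THF, −20 °C → 0 °C
Reagents that add atoms: N,O-dimethylhydroxylamine hydrochloride (CNOC.Cl)
Why: Direct ester-to-Weinreb-amide aminolysis by the chloromagnesium amide formed in the flask; the ketal is stable to the basic conditions.

Step 6
Reactants: 6 methyl 3-oxo-2-[(2,4,6-trimethoxy-3-methylphenyl)methyl]pentanoate; 8 2-(2-ethyl-1,3-dioxolan-2-yl)-N-methoxy-N-methylacetamide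
Product: 11 methyl 6-(2-ethyl-1,3-dioxolan-2-yl)-4-methyl-3,5-dioxo-2-[(2,4,6-trimethoxy-3-methylphenyl)methyl]hexanoate (diastereomer mixture), via dilithium dienolate 9 (not isolated), via tetrahedral adduct 10 (not isolated)
Conditions: LiN(i-Pr)2 (2.2 equiv), THF, −78 °C → 0 °C; then 8 (1.1 equiv), −78 °C → −20 °C; then AcOH, −78 °C
Reagents that add atoms: none
Why: γ-Acylation of a β-keto ester dianion with a Weinreb amide; the second deprotonation occurs at the ethyl CH2, the only γ-position, and that carbon is the most nucleophilic site of 9. The N-methoxy chelate 10 survives until the acid quench, so the very acidic C4–H of 11 is never exposed to unreacted dianion.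

Step 7
Reactants: 11 methyl 6-(2-ethyl-1,3-dioxolan-2-yl)-4-methyl-3,5-dioxo-2-[(2,4,6-trimethoxy-3-methylphenyl)methyl]hexanoate
Product: 12 methyl 4-methyl-3,5,7-trioxo-2-[(2,4,6-trimethoxy-3-methylphenyl)methyl]nonanoate (diastereomer mixture)
Conditions: 1 M HCl, THF, rt
Reagents that add atoms: water (O)
Why: Acid-catalysed ketal hydrolysis; dilute acid at room temperature should free the C7 ketone without the dehydrative pyranone closure that stronger acid or heat would cause, and aryl methyl ethers and the ester are untouched.

Step 8
Reactants: 12 methyl 4-methyl-3,5,7-trioxo-2-[(2,4,6-trimethoxy-3-methylphenyl)methyl]nonanoate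
Product: 13 1-[2,4,6-trihydroxy-3-methyl-5-[(2,4,6-trimethoxy-3-methylphenyl)methyl]phenyl]propan-1-one
Conditions: Mg(OMe)2 (5 equiv), MeOH, rt → 65 °C, Ar; then 1 M HCl, 0 °C
Reagents that add atoms: none
Why: Intramolecular Claisen (Dieckmann-type) condensation of a 3,5,7-triketo ester, the known magnesium alkoxide route from such chains to acylphloroglucinols. Mg(OMe)2 turns the acidic sites C2, C4 and C6 into magnesium-chelated enolates; the C6 carbon of the C5/C7 diketonate adds to the C1 ester carbonyl, methoxide leaves, and the 2-acylcyclohexane-1,3,5-trione tautomerises to the magnesium phenoxide of 13, which the acid work-up protonates. Ring A closes by 6-exo-trig attack on the ester carbonyl (as an enolate closure, 6-enolendo-exo-trig, also allowed), forming the A1–A6 bond. No stereocentre is formed, and the two enolisable centres of 12 (C2 and C4) become sp2 ring carbons, so the diastereomer mixture converges. The selectivity needed is C-acylation of C6 at C1 in preference to aldol attack of C2 on the C7 ketone, lactonisation to a pyranone, and retro-Claisen cleavage of the chain. The aldol adduct would have a quaternary C2 bearing both the arylmethyl group and the ester, cannot dehydrate to an arene and should revert; a pyranone is reopened by methoxide; and chelation keeps the dicarbonyl units as enolates, which resist methoxide attack. Only the Claisen product leaves these equilibria, through aromatisation and phenoxide formation. Ring B, a trimethyl ether with no acidic or electrophilic site, is a spectator.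

Step 9
Reactants: 13 1-[2,4,6-trihydroxy-3-methyl-5-[(2,4,6-trimethoxy-3-methylphenyl)methyl]phenyl]propan-1-one
Product: 15 1-[2,4,6-trihydroxy-3-methyl-5-[(2,4,6-trimethoxy-3-methyl-5-propanoylphenyl)methyl]phenyl]propan-1-one, via ring A propanoate ester 14 (not isolated)
Conditions: (EtCO)2O (4 equiv), BF3·OEt2 (4 equiv), CH2Cl2, 0 °C → rt; then K2CO3, MeOH, rt; 1 M HCl
Reagents that add atoms: propanoic anhydride (CCC(=O)OC(=O)CC)
Why: Friedel–Crafts acylation; ring A has no free carbon and ring B only B3, activated by three methoxy groups, so C-acylation can go to one position only. The ring A hydroxyl esterified in passing is released by methanolysis, which is safe for the bridge because ring B has no free hydroxyl at this stage.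

Step 10
Reactants: 15 1-[2,4,6-trihydroxy-3-methyl-5-[(2,4,6-trimethoxy-3-methyl-5-propanoylphenyl)methyl]phenyl]propan-1-one
Product: 16 1-[3-[(2,4-dihydroxy-6-methoxy-5-methyl-3-propanoylphenyl)methyl]-2,4,6-trihydroxy-5-methylphenyl]propan-1-one (target)
Conditions: BCl3 (1 M in CH2Cl2, 6 equiv), CH2Cl2, −78 °C → rt; then H2O, 0 °C
Reagents that add atoms: none
Why: Chelation-controlled cleavage of aryl methyl ethers ortho to a carbonyl; BCl3 bound to the ring B ketone removes the methyl groups at B2 and B4 through six-membered chelates, while the B6 ether, para to the ketone, lacks this assistance and should survive. Ring A has no ether, and excess reagent covers the boron taken up by its phenols and ketone.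

## Compound list

1 | 2,4,6-trimethoxytoluene (1,3,5-trimethoxy-2-methylbenzene) | Cc1c(OC)cc(OC)cc1OC | starting material
2 | N-methyl-N-[(2,4,6-trimethoxy-3-methylphenyl)methylidene]methanaminium chloride | C[N+](C)=Cc1c(OC)cc(OC)c(C)c1OC.[Cl-] | intermediate
3 | 2,4,6-trimethoxy-3-methylbenzaldehyde | O=Cc1c(OC)cc(OC)c(C)c1OC | intermediate
4 | methyl 3-oxopentanoate | CCC(=O)CC(=O)OC | starting material
5 | methyl 3-oxo-2-[(2,4,6-trimethoxy-3-methylphenyl)methylidene]pentanoate (E/Z mixture) | CCC(=O)C(=Cc1c(OC)cc(OC)c(C)c1OC)C(=O)OC | intermediate
6 | methyl 3-oxo-2-[(2,4,6-trimethoxy-3-methylphenyl)methyl]pentanoate (racemic) | CCC(=O)C(Cc1c(OC)cc(OC)c(C)c1OC)C(=O)OC | intermediate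
7 | methyl 2-(2-ethyl-1,3-dioxolan-2-yl)acetate | CCC1(CC(=O)OC)OCCO1 | intermediate
8 | 2-(2-ethyl-1,3-dioxolan-2-yl)-N-methoxy-N-methylacetamide | CCC1(CC(=O)N(C)OC)OCCO1 | intermediate
9 | dilithium 1-methoxy-2-[(2,4,6-trimethoxy-3-methylphenyl)methyl]penta-1,3-diene-1,3-diolate (dianion of 6) | CC=C([O-])C(Cc1c(OC)cc(OC)c(C)c1OC)=C([O-])OC.[Li+].[Li+] | intermediate
10 | dilithium 6-(2-ethyl-1,3-dioxolan-2-yl)-1-methoxy-5-[methoxy(methyl)amino]-4-methyl-3-oxo-2-[(2,4,6-trimethoxy-3-methylphenyl)methyl]hex-1-ene-1,5-diolate (tetrahedral adduct) | CCC1(CC([O-])(N(C)OC)C(C)C(=O)C(Cc2c(OC)cc(OC)c(C)c2OC)=C([O-])OC)OCCO1.[Li+].[Li+] | intermediate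
11 | methyl 6-(2-ethyl-1,3-dioxolan-2-yl)-4-methyl-3,5-dioxo-2-[(2,4,6-trimethoxy-3-methylphenyl)methyl]hexanoate (diastereomer mixture) | CCC1(CC(=O)C(C)C(=O)C(Cc2c(OC)cc(OC)c(C)c2OC)C(=O)OC)OCCO1 | intermediate
12 | methyl 4-methyl-3,5,7-trioxo-2-[(2,4,6-trimethoxy-3-methylphenyl)methyl]nonanoate (diastereomer mixture) | CCC(=O)CC(=O)C(C)C(=O)C(Cc1c(OC)cc(OC)c(C)c1OC)C(=O)OC | intermediate
13 | 1-[2,4,6-trihydroxy-3-methyl-5-[(2,4,6-trimethoxy-3-methylphenyl)methyl]phenyl]propan-1-one | CCC(=O)c1c(O)c(C)c(O)c(Cc2c(OC)cc(OC)c(C)c2OC)c1O | intermediate
14 | 3,5-dihydroxy-2-methyl-4-propanoyl-6-[(2,4,6-trimethoxy-3-methyl-5-propanoylphenyl)methyl]phenyl propanoate | CCC(=O)Oc1c(C)c(O)c(C(=O)CC)c(O)c1Cc1c(OC)c(C(=O)CC)c(OC)c(C)c1OC | intermediate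
15 | 1-[2,4,6-trihydroxy-3-methyl-5-[(2,4,6-trimethoxy-3-methyl-5-propanoylphenyl)methyl]phenyl]propan-1-one | CCC(=O)c1c(O)c(C)c(O)c(Cc2c(OC)c(C(=O)CC)c(OC)c(C)c2OC)c1O | intermediate
16 | 1-[3-[(2,4-dihydroxy-6-methoxy-5-methyl-3-propanoylphenyl)methyl]-2,4,6-trihydroxy-5-methylphenyl]propan-1-one | CCC(=O)c1c(O)c(C)c(O)c(Cc2c(O)c(C(=O)CC)c(O)c(C)c2OC)c1O | target

## Step count and least certain steps

Total step count: 10. Longest linear sequence: 8 steps (steps 1, 2, 3, 6, 7, 8, 9, 10, from 1); steps 4 and 5 form the side branch to 8.

**Step 8 (key step).** The most likely failure is that ring closure is slower than breakdown of the chain. The ester carbonyl sits beside the branched, bulky C2, so methoxide may cut the triketone by retro-Claisen cleavage, or the chain may rest as a lactone, before C6 reaches C1. Fallback: ring A is not built from a chain but bought as an arene and joined to ring B. Starting from 3, reduction with NaBH4 in MeOH gives the benzylic alcohol (2,4,6-trimethoxy-3-methylphenyl)methanol F1. Separately, 2-methylbenzene-1,3,5-triol F2 is C-acylated with propanoic acid and BF3·OEt2 at 80 °C to 1-(2,4,6-trihydroxy-3-methylphenyl)propan-1-one F3; its two free positions are equivalent. F1 is then added slowly to an excess of F3 with catalytic p-TsOH in MeCN at rt, and the benzylic cation is captured by the only free ring carbon of F3. The sequence returns to the route at 13.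

**Step 6.** The likely failure is proton transfer from the α-CH2 of the amide to the strongly basic dianion, possibly followed by β-elimination that opens the dioxolane. This would compete with a slow attack of the secondary γ-carbanion on an amide carbonyl that has a quaternary β-carbon. Fallback: an aldol–oxidation sequence with a more electrophilic partner. Starting from 8, reduction with i-Bu2AlH in THF at −78 °C gives 2-(2-ethyl-1,3-dioxolan-2-yl)acetaldehyde F4. Addition of the dianion 9 to F4 at −78 °C gives the aldol methyl 6-(2-ethyl-1,3-dioxolan-2-yl)-5-hydroxy-4-methyl-3-oxo-2-[(2,4,6-trimethoxy-3-methylphenyl)methyl]hexanoate F5. Oxidation with Dess–Martin periodinane in CH2Cl2 returns to the route at 11.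

**Step 9.** The likely failure is acid-induced scission of the bridge. Ipso-protonation of ring B at B1 would let ring A leave as a hydroxyl-stabilised quinone methide before B3 is acylated, and the free phenols would also be esterified and bound to boron in an uncontrolled way. Fallback: the phenols are capped first, which removes the stabilisation of that leaving group. Starting from 13, Ac2O, pyridine and DMAP give 2-methyl-4-propanoyl-6-[(2,4,6-trimethoxy-3-methylphenyl)methyl]benzene-1,3,5-triyl triacetate F6. Acylation with EtCOCl and SnCl4 in CH2Cl2 at −20 °C → 0 °C gives 2-methyl-4-propanoyl-6-[(2,4,6-trimethoxy-3-methyl-5-propanoylphenyl)methyl]benzene-1,3,5-triyl triacetate F7. Methanolysis with K2CO3 in MeOH returns to the route at 15.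

**Step 10.** The likely failure is stalling after the first ether cleavage, because the ketone oxygen is then tied up in the boron chelate of the new phenoxide. Forcing the reaction risks loss of the B6 methyl group or scission of the bridge. Fallback: the two ethers are removed in two stages by different mechanisms. Starting from 15, BCl3 (2 to 3 equiv) at −78 °C → 0 °C is stopped at the mono-phenol, 1-[2,4,6-trihydroxy-3-[(4-hydroxy-2,6-dimethoxy-5-methyl-3-propanoylphenyl)methyl]-5-methylphenyl]propan-1-one F8 or its isomer with the ether beside the bridge cleaved, 1-[2,4,6-trihydroxy-3-[(2-hydroxy-4,6-dimethoxy-5-methyl-3-propanoylphenyl)methyl]-5-methylphenyl]propan-1-one F9. Both converge. The remaining ortho ether is then removed with MgI2·OEt2 in toluene at 80 °C, where iodide attacks the methyl group of the magnesium-chelated ether. This returns to the route at 16.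

**Step 2.** The likely failure is slow condensation of the deactivated, di-ortho-substituted aldehyde, so that Michael addition of a second keto ester to the product competes. Fallback: the C2–CH2 bond is made by alkylation instead. Starting from 3, the benzylic alcohol F1 (made as described under step 8) is treated with PBr3 in Et2O at −20 °C to give 2-(bromomethyl)-1,3,5-trimethoxy-4-methylbenzene F10. F10 is used at once, without purification, to alkylate the sodium enolate of 4 (NaH, THF, 0 °C). This returns to the route at 6 and bypasses 5.

## Further compounds

F1 | step 8 | (2,4,6-trimethoxy-3-methylphenyl)methanol | OCc1c(OC)cc(OC)c(C)c1OC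
F2 | step 8 | 2-methylbenzene-1,3,5-triol | Cc1c(O)cc(O)cc1O
F3 | step 8 | 1-(2,4,6-trihydroxy-3-methylphenyl)propan-1-one | CCC(=O)c1c(O)cc(O)c(C)c1O
F4 | step 6 | 2-(2-ethyl-1,3-dioxolan-2-yl)acetaldehyde | CCC1(CC=O)OCCO1
F5 | step 6 | methyl 6-(2-ethyl-1,3-dioxolan-2-yl)-5-hydroxy-4-methyl-3-oxo-2-[(2,4,6-trimethoxy-3-methylphenyl)methyl]hexanoate (diastereomer mixture) | CCC1(CC(O)C(C)C(=O)C(Cc2c(OC)cc(OC)c(C)c2OC)C(=O)OC)OCCO1
F6 | step 9 | 2-methyl-4-propanoyl-6-[(2,4,6-trimethoxy-3-methylphenyl)methyl]benzene-1,3,5-triyl triacetate | CCC(=O)c1c(OC(C)=O)c(C)c(OC(C)=O)c(Cc2c(OC)cc(OC)c(C)c2OC)c1OC(C)=O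
F7 | step 9 | 2-methyl-4-propanoyl-6-[(2,4,6-trimethoxy-3-methyl-5-propanoylphenyl)methyl]benzene-1,3,5-triyl triacetate | CCC(=O)c1c(OC(C)=O)c(C)c(OC(C)=O)c(Cc2c(OC)c(C(=O)CC)c(OC)c(C)c2OC)c1OC(C)=O
F8 | step 10 | 1-[2,4,6-trihydroxy-3-[(4-hydroxy-2,6-dimethoxy-5-methyl-3-propanoylphenyl)methyl]-5-methylphenyl]propan-1-one | CCC(=O)c1c(O)c(C)c(O)c(Cc2c(OC)c(C(=O)CC)c(O)c(C)c2OC)c1O
F9 | step 10 | 1-[2,4,6-trihydroxy-3-[(2-hydroxy-4,6-dimethoxy-5-methyl-3-propanoylphenyl)methyl]-5-methylphenyl]propan-1-one | CCC(=O)c1c(O)c(C)c(O)c(Cc2c(O)c(C(=O)CC)c(OC)c(C)c2OC)c1O
F10 | step 2 | 2-(bromomethyl)-1,3,5-trimethoxy-4-methylbenzene | BrCc1c(OC)cc(OC)c(C)c1OC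
A1 | alternative 1 | 3-(benzyloxy)-5-methoxy-6-methyl-2-(trimethylsilyl)phenyl trifluoromethanesulfonate | Cc1c(OC)cc(OCc2ccccc2)c([Si](C)(C)C)c1OS(=O)(=O)C(F)(F)F
A2 | alternative 1 | propanoic acid | CCC(=O)O
A3 | alternative 1 | 1-[6-(benzyloxy)-2-hydroxy-4-methoxy-3-methylphenyl]propan-1-one | CCC(=O)c1c(O)c(C)c(OC)cc1OCc1ccccc1
A4 | alternative 2 | 3-ethoxy-2-methylcyclobut-2-en-1-one | CCOC1=C(C)C(=O)C1
A5 | alternative 2 | 1,3,5-tris(benzyloxy)-2-(3-methoxyprop-2-yn-1-yl)-4-methylbenzene | COC#CCc1c(OCc2ccccc2)cc(OCc2ccccc2)c(C)c1OCc1ccccc1
A6 | alternative 2 | 5-ethoxy-3-methoxy-4-methyl-2-[[2,4,6-tris(benzyloxy)-3-methylphenyl]methyl]phenol | COc1c(C)c(OCC)cc(O)c1Cc1c(OCc2ccccc2)cc(OCc2ccccc2)c(C)c1OCc1ccccc1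
A7 | alternative 3 | 2-methylcyclohexane-1,3-dione | CC1C(=O)CCCC1=O
A8 | alternative 3 | 2-(tert-butyldimethylsilyloxy)-4-methoxy-3-methyl-1-[(2,4,6-trimethoxy-3-methylphenyl)methyl]cyclohexa-1,3-diene | COC1=C(C)C(O[Si](C)(C)C(C)(C)C)=C(Cc2c(OC)cc(OC)c(C)c2OC)CC1
A9 | alternative 3 | 1-ethoxypent-1-yn-3-one | CCOC#CC(=O)CC
A10 | alternative 3 | 1-[2-ethoxy-4-hydroxy-6-methoxy-5-methyl-3-[(2,4,6-trimethoxy-3-methylphenyl)methyl]phenyl]propan-1-one | CCOc1c(C(=O)CC)c(OC)c(C)c(O)c1Cc1c(OC)cc(OC)c(C)c1OC
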